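**Retrosynthetic overview**

- Target 21 is fisetinidol-(4β→6)-mollisacacidin. The lower 3,4-trans diol is made last by hydride reduction of the lower C4 ketone (20), after all protecting groups are gone.
- The lower pyran ring (O1–C2–C3–C4–C4a–C8a) is made late by a 5→6 α-ketol ring expansion of a 3-hydroxy-2-aryl-2,3-dihydrobenzofuran-3-carbaldehyde (17→18). The formyl carbon is inserted as C3 between C2 and the future C4.
- Enabling feature: in the lower unit C3(OH)/C4(O) is an α-ketol pair, and C4 sits on the A-ring carbon C4a (para to O7, ortho to O1). The dihydroflavonol is therefore the conjugated, more stable isomer of a five-ring α-hydroxy aldehyde. The contracted ring has no ionisable C4–O bond, and its resorcinol-type ring is a clean nucleophile at the future C6.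
- The interflavanoid bond C4(upper)–C6(lower) is formed by Friedel–Crafts capture of the upper flavan-4-yl cation. The lower ring is delivered to the β-face by a temporary O3–Si(i-Pr)2–O7' tether (seven-membered ring, 3,4-cis).
- Both halves come from one dihydrobenzofuran α-hydroxy ester 9. Its C2 is set by Rh-catalysed asymmetric C–H insertion and all other centres are relayed from it. Ring order: furan ring → upper pyranone (same ring expansion, step 7) → silaketal ring → lower pyranone.

Key step: step 13

Remark: compound 1 is taken as a catalogue compound, and Rh2(R-PTTL)4 is taken to give the (2S,3R) ester 7 in step 4; if the sense of induction on this substrate is opposite, the enantiomeric catalyst is used.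

Flavan numbering is used for chromane units; primed locants refer to the lower (dihydrobenzofuran or chromane) unit of the dimers.

Step 1
Reactants: 1 6-hydroxybenzofuran-2(3H)-one
Product: 2 6-[(triisopropylsilyl)oxy]benzofuran-2(3H)-one
Conditions: TIPSCl, imidazole, DMF, 0 °C → rt
Reagents that add atoms: triisopropylsilyl chloride, CC(C)[Si](Cl)(C(C)C)C(C)C
Why: Phenol silylation under imidazole catalysis, which leaves the aryl lactone closed so that the second phenolic oxygen stays masked and the two oxygens are differentiated.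

Step 2
Reactants: 2 6-[(triisopropylsilyl)oxy]benzofuran-2(3H)-one; 3 3,4-bis(benzyloxy)benzyl chloride
Product: 5 methyl 2-{2-[3,4-bis(benzyloxy)benzyloxy]-4-[(triisopropylsilyl)oxy]phenyl}acetate, via sodium phenolate 4 (not isolated)
Conditions: NaOMe (1.05 equiv), MeOH/THF, −20 °C; then 3, Bu4NI (cat.), DMF, rt
Reagents that add atoms: sodium methoxide, C[O-].[Na+]
Why: Methanolysis of the activated aryl lactone should free only the ortho phenoxide, which is then O-alkylated by the benzylic chloride (Williamson ether synthesis), placing the future B-ring benzyl group on the oxygen that becomes O1.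

Step 3
Reactants: 5 methyl 2-{2-[3,4-bis(benzyloxy)benzyloxy]-4-[(triisopropylsilyl)oxy]phenyl}acetate
Product: 6 methyl 2-{2-[3,4-bis(benzyloxy)benzyloxy]-4-[(triisopropylsilyl)oxy]phenyl}-2-diazoacetate
Conditions: p-ABSA, DBU, MeCN, 0 °C → rt
Reagents that add atoms: 4-acetamidobenzenesulfonyl azide, CC(=O)Nc1ccc(cc1)S(=O)(=O)N=[N+]=[N-]
Why: Regitz diazo transfer to an aryl acetate is the standard entry to aryldiazoacetates and tolerates the silyl and benzyl ethers.

Step 4
Reactants: 6 methyl 2-{2-[3,4-bis(benzyloxy)benzyloxy]-4-[(triisopropylsilyl)oxy]phenyl}-2-diazoacetate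
Product: 7 methyl (2S,3R)-2-[3,4-bis(benzyloxy)phenyl]-6-[(triisopropylsilyl)oxy]-2,3-dihydrobenzofuran-3-carboxylate (2,3-cis)
Conditions: Rh2(R-PTTL)4 (1 mol %), toluene, −60 °C → rt
Reagents that add atoms: none
Why: Intramolecular 1,5 C–H insertion of the rhodium(II) donor/acceptor carbenoid into the electron-rich benzylic ether C–H closes the dihydrofuran ring; the chiral carboxylate ligands set C2, the only stereocentre of the route made by a catalyst, and C3 (cis by the insertion geometry) is erased in step 5.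

Step 5
Reactants: 7 methyl (2S,3R)-2-[3,4-bis(benzyloxy)phenyl]-6-[(triisopropylsilyl)oxy]-2,3-dihydrobenzofuran-3-carboxylate
Product: 9 methyl (2R,3S)-2-[3,4-bis(benzyloxy)phenyl]-3-hydroxy-6-[(triisopropylsilyl)oxy]-2,3-dihydrobenzofuran-3-carboxylate (3-OH trans to the 2-aryl group), via potassium enolate 8 (not isolated)
Conditions: KHMDS, THF, −78 °C; then 2-(phenylsulfonyl)-3-phenyloxaziridine, −78 °C; NH4Cl
Reagents that add atoms: 2-(phenylsulfonyl)-3-phenyloxaziridine, O1C(c2ccccc2)N1S(=O)(=O)c1ccccc1
Why: Sulfonyloxaziridine hydroxylation of the ester enolate should occur on the face anti to the C2 aryl group (substrate control), giving the tertiary alcohol trans to the aryl group; β-elimination of the aryloxide is disfavoured because the C2–O1 bond lies in the nodal plane of the exocyclic enolate.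

Step 6
Reactants: 9 methyl (2R,3S)-2-[3,4-bis(benzyloxy)phenyl]-3-hydroxy-6-[(triisopropylsilyl)oxy]-2,3-dihydrobenzofuran-3-carboxylate
Product: 10 (2R,3S)-2-[3,4-bis(benzyloxy)phenyl]-3-hydroxy-6-[(triisopropylsilyl)oxy]-2,3-dihydrobenzofuran-3-carbaldehyde
Conditions: DIBAL-H (2.5 equiv), CH2Cl2, −78 °C; Rochelle salt
Reagents that add atoms: none
Why: Partial reduction of an α-hydroxy ester, in which the neighbouring aluminium alkoxide chelates the tetrahedral hemiacetal so that the aldehyde is released only on work-up.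

Step 7
Reactants: 10 (2R,3S)-2-[3,4-bis(benzyloxy)phenyl]-3-hydroxy-6-[(triisopropylsilyl)oxy]-2,3-dihydrobenzofuran-3-carbaldehyde
Product: 11 (2R,3R)-2-[3,4-bis(benzyloxy)phenyl]-3-hydroxy-7-[(triisopropylsilyl)oxy]chroman-4-one (2,3-trans; protected fustin)
Conditions: Al(Ot-Bu)3 (0.3 equiv), toluene, 50 °C
Reagents that add atoms: none
Why: The same α-ketol ring expansion as in step 13 (mechanism and stereocontrol given there), here on the monomer: C2 shifts from the carbinol carbon to the chelated formyl carbon with retention, and the new C3 is set trans to the 2-aryl group.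

Step 8
Reactants: 9 methyl (2R,3S)-2-[3,4-bis(benzyloxy)phenyl]-3-hydroxy-6-[(triisopropylsilyl)oxy]-2,3-dihydrobenzofuran-3-carboxylate
Product: 12 methyl (2R,3S)-2-[3,4-bis(benzyloxy)phenyl]-3,6-dihydroxy-2,3-dihydrobenzofuran-3-carboxylate
Conditions: TBAF, AcOH, THF, 0 °C
Reagents that add atoms: none
Why: Buffered fluoride cleavage of the aryl silyl ether frees the phenol that will carry the tether and activate the neighbouring ring carbon.

Step 9
Reactants: 11 (2R,3R)-2-[3,4-bis(benzyloxy)phenyl]-3-hydroxy-7-[(triisopropylsilyl)oxy]chroman-4-one; 12 methyl (2R,3S)-2-[3,4-bis(benzyloxy)phenyl]-3,6-dihydroxy-2,3-dihydrobenzofuran-3-carboxylate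
Product: 14 diisopropylsilylene acetal joining O-3 of 11 to O-6 of 12 (upper unit 2R,3R ketone; lower unit 2R,3S α-hydroxy ester), via chlorosilane 13 (not isolated)
Conditions: i-Pr2SiCl2 (3 equiv), imidazole, CH2Cl2, 0 °C; evaporate excess silane; then 12, imidazole, DMAP (cat.), DMF, rt
Reagents that add atoms: dichlorodiisopropylsilane, CC(C)[Si](Cl)(Cl)C(C)C
Why: Stepwise unsymmetrical silyl ketal formation (silicon-tether methodology), in which the hindered secondary 3-OH is first converted with excess dichlorosilane into the monochlorosilane, which then silylates the unhindered phenol of 12 in preference to its tertiary alcohol.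

Step 10
Reactants: 14 diisopropylsilylene acetal joining O-3 of 11 to O-6 of 12
Product: 15 the flavan-4-ol of 14 (upper unit 2R,3S,4R; 3,4-trans; lower unit unchanged)
Conditions: NaBH4, CeCl3·7H2O, MeOH/THF, −40 °C
Reagents that add atoms: none
Why: Luche reduction should reduce the aryl ketone chemoselectively beside the α-hydroxy ester and the silyl ethers, mainly by axial hydride delivery to the 4α-alcohol, whose configuration is of no consequence because C4 is ionised in step 11.

Step 11
Reactants: 15 the flavan-4-ol of 14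
Product: 16 cyclic silaketal in which C4 of the upper (2R,3S)-flavan unit is bonded (4β; 3,4-cis) to C5' of the lower (2R,3S)-dihydrobenzofuran α-hydroxy ester (seven-membered ring C4–C3–O–Si(i-Pr)2–O–C6'–C5')
Conditions: TMSOTf (0.2 equiv), CH2Cl2 (2 mM), 4 Å MS, −40 °C; Et3N
Reagents that add atoms: none
Why: Acid ionises the benzylic 4-OH to the flavan-4-yl cation (stabilised by para-O7 and ortho-O1), which is captured at C5' (para to O1', ortho to the tether oxygen) in an intramolecular Friedel–Crafts alkylation closing the seven-membered silaketal ring in the 7-exo mode; because the nucleophile hangs from the β-oriented O3, the new C4 stereocentre is formed with the aryl group cis to O3 (tethered aryl delivery), and the lower unit cannot ionise since its benzylic C–O bonds adjoin the ester-bearing quaternary carbon.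

Step 12
Reactants: 16 cyclic silaketal with the lower unit as methyl ester
Product: 17 the corresponding lower-unit aldehyde (lower unit (2R,3S)-3-hydroxy-2,3-dihydrobenzofuran-3-carbaldehyde; rest as in 16)
Conditions: DIBAL-H (2.5 equiv), CH2Cl2, −78 °C; Rochelle salt
Reagents that add atoms: none
Why: Partial reduction of the α-hydroxy ester as in step 6, with the tertiary hydroxyl as the only free OH in the molecule and the silaketal, silyl ether and benzyl ethers inert to the hydride.

Step 13
Reactants: 17 the lower-unit aldehyde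
Product: 18 cyclic silaketal of the dimer whose lower unit is the (2R,3R)-3-hydroxychroman-4-one (protected fisetinidol-(4β→6)-fustin)
Conditions: Al(Ot-Bu)3 (0.3 equiv), toluene, 50 °C
Reagents that add atoms: none
Why: Aluminium exchanges onto the tertiary C3'–OH and chelates the formyl oxygen (O–C–C=O syn-periplanar), whereupon the ring bond C2'–C3' shifts suprafacially to the formyl carbon while C3' becomes the aryl ketone, so the dihydrofuran ring (O1', C2', C3', C3a', C7a') grows by the formyl carbon into the pyranone ring O1–C2–C3–C4–C4a–C8a. This is an α-ketol (acyloin) rearrangement with ring expansion of a cyclic tertiary α-hydroxy aldehyde, the reaction type of the D-homoannulation of 17-hydroxy-20-oxosteroids and of the rearrangement of 1-hydroxycycloalkanecarbaldehydes to 2-hydroxycycloalkanones. No ring is closed by cyclisation: the six-membered ring arises by a 1,2-shift (5→6 expansion) in which the migrating C2 keeps its configuration. The new C3 stereocentre is set by the chelate: with the formyl group cis to the 2-aryl group and O–Al syn to C=O, C2 reaches the formyl face that gives the 2,3-trans (2R,3R) ketol, which is also the thermodynamic epimer at this enolisable centre. The step needs the shift of C2 and not of the electron-rich aryl carbon C3a': C2 is an α-aryloxy, p-alkoxybenzylic carbon of high migratory aptitude, and only its shift gives the ketone conjugated to the ring bearing para-O7 and ortho-O1 (the driving force, aldehyde → vinylogous ester); should C3a' shift, the ring still expands to the isomeric 4-hydroxy-3-ketone, which is expected to transpose through the C3/C4 enediol to the same ketol without touching C2. Chemoselectivity rests on the single free hydroxyl of 17, which places the Lewis acid where it is needed, and on the C2'–O1' bond being deactivated towards ionisation by the adjacent C(OH)CHO carbon.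

Step 14
Reactants: 18 cyclic silaketal of the protected dimer
Product: 19 3',4',3'',4''-tetra-O-benzyl-fisetinidol-(4β→6)-(2R,3R)-fustin
Conditions: TBAF, AcOH, THF, 0 °C → rt
Reagents that add atoms: none
Why: Fluoride cleaves both Si–O bonds of the tether and the aryl triisopropylsilyl ether, and the acetic acid buffer protects the base-sensitive dihydroflavonol from C2 epimerisation and ring contraction.

Step 15
Reactants: 19 3',4',3'',4''-tetra-O-benzyl-fisetinidol-(4β→6)-(2R,3R)-fustin
Product: 20 fisetinidol-(4β→6)-(2R,3R)-fustin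
Conditions: H2 (1 atm), Pd(OH)2/C, THF/MeOH, rt
Reagents that add atoms: none
Why: Neutral hydrogenolysis removes the four benzyl ethers while the cyclic benzylic C2–O1 ethers, the diarylmethine C4 and the vinylogous-ester ketone are retained, and it is done before the acid- and hydrogenolysis-labile 4-hydroxyl exists.

Step 16
Reactants: 20 fisetinidol-(4β→6)-(2R,3R)-fustin
Product: 21 fisetinidol-(4β→6)-mollisacacidin (upper unit 2R,3S,4S; lower unit 2R,3S,4R; target)
Conditions: NaBH4, EtOH, 0 °C; pH 6 phosphate buffer work-up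
Reagents that add atoms: none
Why: Borohydride reduction of the dihydroflavonol carbonyl by axial hydride delivery to the half-chair pyranone with equatorial 2-aryl and 3-OH groups should give the equatorial 4α-alcohol, i.e. the 2,3-trans-3,4-trans (4R) diol known for fustin-type substrates, under conditions that do not ionise the product.

**Compound list**

1 | 6-hydroxybenzofuran-2(3H)-one | O=C1Cc2ccc(O)cc2O1 | starting material
2 | 6-[(triisopropylsilyl)oxy]benzofuran-2(3H)-one | O=C1Cc2ccc(O[Si](C(C)C)(C(C)C)C(C)C)cc2O1 | intermediate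
3 | 3,4-bis(benzyloxy)benzyl chloride | ClCc1ccc(OCc2ccccc2)c(OCc2ccccc2)c1 | starting material
4 | sodium 2-(2-methoxy-2-oxoethyl)-5-[(triisopropylsilyl)oxy]phenolate | COC(=O)Cc1ccc(O[Si](C(C)C)(C(C)C)C(C)C)cc1[O-].[Na+] | intermediate
5 | methyl 2-{2-[3,4-bis(benzyloxy)benzyloxy]-4-[(triisopropylsilyl)oxy]phenyl}acetate | COC(=O)Cc1ccc(O[Si](C(C)C)(C(C)C)C(C)C)cc1OCc1ccc(OCc2ccccc2)c(OCc2ccccc2)c1 | intermediate
6 | methyl 2-{2-[3,4-bis(benzyloxy)benzyloxy]-4-[(triisopropylsilyl)oxy]phenyl}-2-diazoacetate | COC(=O)C(=[N+]=[N-])c1ccc(O[Si](C(C)C)(C(C)C)C(C)C)cc1OCc1ccc(OCc2ccccc2)c(OCc2ccccc2)c1 | intermediate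
7 | methyl (2S,3R)-2-[3,4-bis(benzyloxy)phenyl]-6-[(triisopropylsilyl)oxy]-2,3-dihydrobenzofuran-3-carboxylate (2,3-cis) | CC(C)[Si](C(C)C)(C(C)C)Oc1ccc2c(c1)O[C@H](c1ccc(OCc3ccccc3)c(OCc3ccccc3)c1)[C@@H]2C(=O)OC | intermediate
8 | potassium enolate of 7 (2R; enolate geometry not defined) | COC([O-])=C1c2ccc(O[Si](C(C)C)(C(C)C)C(C)C)cc2O[C@@H]1c1ccc(OCc2ccccc2)c(OCc2ccccc2)c1.[K+] | intermediate
9 | methyl (2R,3S)-2-[3,4-bis(benzyloxy)phenyl]-3-hydroxy-6-[(triisopropylsilyl)oxy]-2,3-dihydrobenzofuran-3-carboxylate | CC(C)[Si](C(C)C)(C(C)C)Oc1ccc2c(c1)O[C@H](c1ccc(OCc3ccccc3)c(OCc3ccccc3)c1)[C@]2(O)C(=O)OC | intermediate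
10 | (2R,3S)-2-[3,4-bis(benzyloxy)phenyl]-3-hydroxy-6-[(triisopropylsilyl)oxy]-2,3-dihydrobenzofuran-3-carbaldehyde | CC(C)[Si](C(C)C)(C(C)C)Oc1ccc2c(c1)O[C@H](c1ccc(OCc3ccccc3)c(OCc3ccccc3)c1)[C@]2(O)C=O | intermediate
11 | (2R,3R)-2-[3,4-bis(benzyloxy)phenyl]-3-hydroxy-7-[(triisopropylsilyl)oxy]chroman-4-one | CC(C)[Si](C(C)C)(C(C)C)Oc1ccc2c(c1)O[C@H](c1ccc(OCc3ccccc3)c(OCc3ccccc3)c1)[C@@H](O)C2=O | intermediate
12 | methyl (2R,3S)-2-[3,4-bis(benzyloxy)phenyl]-3,6-dihydroxy-2,3-dihydrobenzofuran-3-carboxylate | Oc1ccc2c(c1)O[C@H](c1ccc(OCc3ccccc3)c(OCc3ccccc3)c1)[C@]2(O)C(=O)OC | intermediate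
13 | 3-O-[chloro(diisopropyl)silyl] derivative of 11 | CC(C)[Si](C(C)C)(C(C)C)Oc1ccc2c(c1)O[C@H](c1ccc(OCc3ccccc3)c(OCc3ccccc3)c1)[C@@H](O[Si](Cl)(C(C)C)C(C)C)C2=O | intermediate
14 | diisopropylsilylene acetal joining O-3 of 11 to O-6 of 12 | CC(C)[Si](C(C)C)(C(C)C)Oc1ccc2c(c1)O[C@H](c1ccc(OCc3ccccc3)c(OCc3ccccc3)c1)[C@@H](O[Si](C(C)C)(C(C)C)Oc1ccc3c(c1)O[C@H](c1ccc(OCc4ccccc4)c(OCc4ccccc4)c1)[C@]3(O)C(=O)OC)C2=O | intermediate
15 | flavan-4-ol of 14 (upper unit 2R,3S,4R) | CC(C)[Si](C(C)C)(C(C)C)Oc1ccc2c(c1)O[C@H](c1ccc(OCc3ccccc3)c(OCc3ccccc3)c1)[C@@H](O[Si](C(C)C)(C(C)C)Oc1ccc3c(c1)O[C@H](c1ccc(OCc4ccccc4)c(OCc4ccccc4)c1)[C@]3(O)C(=O)OC)[C@@H]2O | intermediate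
16 | cyclic silaketal: upper flavan C4 (4β) bonded to C5' of the lower dihydrobenzofuran α-hydroxy ester | CC(C)[Si](C(C)C)(C(C)C)Oc1ccc2c(c1)O[C@H](c1ccc(OCc3ccccc3)c(OCc3ccccc3)c1)[C@@H](O[Si](C(C)C)(C(C)C)O6)[C@H]2c7cc8c(cc76)O[C@H](c1ccc(OCc3ccccc3)c(OCc3ccccc3)c1)[C@]8(O)C(=O)OC | intermediate
17 | lower-unit aldehyde of 16 | CC(C)[Si](C(C)C)(C(C)C)Oc1ccc2c(c1)O[C@H](c1ccc(OCc3ccccc3)c(OCc3ccccc3)c1)[C@@H](O[Si](C(C)C)(C(C)C)O6)[C@H]2c7cc8c(cc76)O[C@H](c1ccc(OCc3ccccc3)c(OCc3ccccc3)c1)[C@]8(O)C=O | intermediate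
18 | cyclic silaketal of the dimer with the lower (2R,3R)-3-hydroxychroman-4-one | CC(C)[Si](C(C)C)(C(C)C)Oc1ccc2c(c1)O[C@H](c1ccc(OCc3ccccc3)c(OCc3ccccc3)c1)[C@@H](O[Si](C(C)C)(C(C)C)O6)[C@H]2c7cc8c(cc76)O[C@H](c1ccc(OCc3ccccc3)c(OCc3ccccc3)c1)[C@@H](O)C8=O | intermediate
19 | 3',4',3'',4''-tetra-O-benzyl-fisetinidol-(4β→6)-(2R,3R)-fustin | Oc1ccc2c(c1)O[C@H](c1ccc(OCc3ccccc3)c(OCc3ccccc3)c1)[C@@H](O)[C@H]2c1cc2c(cc1O)O[C@H](c1ccc(OCc3ccccc3)c(OCc3ccccc3)c1)[C@@H](O)C2=O | intermediate
20 | fisetinidol-(4β→6)-(2R,3R)-fustin | Oc1ccc2c(c1)O[C@H](c1ccc(O)c(O)c1)[C@@H](O)[C@H]2c1cc2c(cc1O)O[C@H](c1ccc(O)c(O)c1)[C@@H](O)C2=O | intermediate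
21 | fisetinidol-(4β→6)-mollisacacidin (CNP0280090.2) | Oc1ccc2c(c1)O[C@H](c1ccc(O)c(O)c1)[C@@H](O)[C@H]2c1cc2c(cc1O)O[C@H](c1ccc(O)c(O)c1)[C@@H](O)[C@@H]2O | target

**Step count and risks**

Total step count: 16. Longest linear sequence: 15 steps (steps 1–7 and 9–16; steps 1–5 and 8 form the shorter branch).

Steps most likely to fail:

Step 13. On the tethered dimer the Lewis acid may cleave the silaketal or open the C2'–O1' bond, or the shift may be slow or run through the aryl-migration channel in the more electron-rich, C-alkylated ring with erosion at C2'. The fallback moves the ring expansion of the lower unit to the monomer stage, where step 7 already delivers it, and couples a ketone-level lower unit through the same tether. It sets out from 11. One part of 11 is desilylated with TBAF/AcOH to (2R,3R)-2-[3,4-bis(benzyloxy)phenyl]-3,7-dihydroxychroman-4-one F1. A second part is reduced with NaBH4 to the 3,4-trans diol F2 and converted with PPTS in methanol into its 4-O-methyl ether F3, which has the 3-OH as its only free hydroxyl. F3 is treated with excess i-Pr2SiCl2 and imidazole to give the chlorosilane F4, which silylates the acidic 7-OH of F1 in preference to its secondary alcohol and gives the silaketal F5. Catalytic TMSOTf at high dilution ionises the 4-methoxy group, and the tethered ring, still activated by para-O1 and the ortho tether oxygen, closes at C6. This gives 18, where the route is rejoined.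

Step 11. The tethered cation may be captured at C7' (between the two oxygens) instead of C5', the acid may cleave a Si–O bond before the C–C bond forms, or intermolecular alkylation may give oligomers. The fallback gives up pre-association and uses the standard intermolecular Lewis-acid coupling of a 4-alkoxyflavan-3-ol with an excess of nucleophile. It sets out from 11 and 12. The 4-O-methyl ether F3 (made from 11 through F2 as described for step 13) is ionised with TMSOTf in CH2Cl2 at −78 °C in the presence of three equivalents of 12. The 3,4-cis (4β) adduct at C5', the 4β-linked dihydroxy dimer F6, is separated by chromatography from its 4α epimer. Its upper 3-OH and lower 6'-OH are then bridged with i-Pr2SiCl2 and imidazole at high dilution to give 16, where the route is rejoined.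

Step 16. Hydride delivery on the polyphenolic substrate may be less face-selective because of catechol–borate complexation, and the new benzylic 4-hydroxyl may ionise and self-condense during work-up. The fallback sets the lower C4 centre one stage earlier, on the benzyl-protected ketone. It sets out from 19, which is reduced with NaBH4 in THF/EtOH to the tetra-O-benzyl ether of the target F7, purified as the 3,4-trans diol. Brief neutral hydrogenolysis (H2, Pd(OH)2/C, EtOAc/MeOH) then gives 21.

Further compounds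
F1 | step 13 | (2R,3R)-2-[3,4-bis(benzyloxy)phenyl]-3,7-dihydroxychroman-4-one | Oc1ccc2c(c1)O[C@H](c1ccc(OCc3ccccc3)c(OCc3ccccc3)c1)[C@@H](O)C2=O
F2 | step 13 | (2R,3S,4R)-2-[3,4-bis(benzyloxy)phenyl]-7-[(triisopropylsilyl)oxy]chromane-3,4-diol | CC(C)[Si](C(C)C)(C(C)C)Oc1ccc2c(c1)O[C@H](c1ccc(OCc3ccccc3)c(OCc3ccccc3)c1)[C@@H](O)[C@@H]2O
F3 | step 13 | (2R,3S,4R)-2-[3,4-bis(benzyloxy)phenyl]-4-methoxy-7-[(triisopropylsilyl)oxy]chroman-3-ol | CC(C)[Si](C(C)C)(C(C)C)Oc1ccc2c(c1)O[C@H](c1ccc(OCc3ccccc3)c(OCc3ccccc3)c1)[C@@H](O)[C@@H]2OC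
F4 | step 13 | 3-O-[chloro(diisopropyl)silyl] derivative of F3 | CC(C)[Si](C(C)C)(C(C)C)Oc1ccc2c(c1)O[C@H](c1ccc(OCc3ccccc3)c(OCc3ccccc3)c1)[C@@H](O[Si](Cl)(C(C)C)C(C)C)[C@@H]2OC
F5 | step 13 | diisopropylsilylene acetal joining O-3 of F3 to O-7 of F1 | CC(C)[Si](C(C)C)(C(C)C)Oc1ccc2c(c1)O[C@H](c1ccc(OCc3ccccc3)c(OCc3ccccc3)c1)[C@@H](O[Si](C(C)C)(C(C)C)Oc1ccc3c(c1)O[C@H](c1ccc(OCc4ccccc4)c(OCc4ccccc4)c1)[C@@H](O)C3=O)[C@@H]2OC
F6 | step 11 | 4β-linked dimer of the (2R,3S)-flavan-3-ol unit (7-O-TIPS) and 12, bonded C4–C5', with free 3-OH and 6'-OH | CC(C)[Si](C(C)C)(C(C)C)Oc1ccc2c(c1)O[C@H](c1ccc(OCc3ccccc3)c(OCc3ccccc3)c1)[C@@H](O)[C@H]2c1cc2c(cc1O)O[C@H](c1ccc(OCc3ccccc3)c(OCc3ccccc3)c1)[C@]2(O)C(=O)OC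
F7 | step 16 | 3',4',3'',4''-tetra-O-benzyl-fisetinidol-(4β→6)-mollisacacidin | Oc1ccc2c(c1)O[C@H](c1ccc(OCc3ccccc3)c(OCc3ccccc3)c1)[C@@H](O)[C@H]2c1cc2c(cc1O)O[C@H](c1ccc(OCc3ccccc3)c(OCc3ccccc3)c1)[C@@H](O)[C@@H]2O
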